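## Analysis of the target

Atom labels used below: C1–C2 is the ethyl group on C3; C4–C7 is the dienyl chain from C3 to the phenyl ring; the six-membered ring is C3, C8, C9, C10, C14, C15 (C8=C9, methyl on C9); the five-membered ring is C10, C11, C12, C13, C14 (C12=C13, methyls on C11 and C13); C15 carries a methyl group and the carboxyl carbon C16. The core is a trans-fused 3a,4,5,7a-tetrahydro-1H-indene in which a cyclohexene and a cyclopentene share the C10–C14 bond. Five contiguous stereocentres are present (3S, 10S, 11R, 14R, 15R): C3 and C15 are vicinal quaternary carbons; the carboxyl group, the dienyl arm and H14 lie on one face of the six-membered ring, and the C15 methyl, the ethyl group, H10 and the C11 methyl on the other. The sensitive parts are the (E,E)-1-phenylbutadiene, the two trisubstituted ring alkenes and a very hindered γ,δ-unsaturated acid that can lactonise onto C8=C9 in strong acid. The difficulty is the vicinal quaternary pair next to a trans ring fusion, together with two ring alkenes that must sit exactly at C8=C9 and C12=C13. The feature used is that C9 and C12, the inner carbons of these two alkenes, are separated only by C10 and C11: joining C9 to C12 gives a cyclobutene (C9, C10, C11, C12) whose single double bond can be converted by metathesis into both ring alkenes. Because H10 and the C11 methyl are cis on the five-membered ring, the C10 side chain and the C11 methyl must be cis on that cyclobutene, and the early steps have to deliver exactly this relationship.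

## Retrosynthetic reasoning

**Acid 27 from ester 26.** The last bond cut is the O–C bond of a 2-silylethyl ester. The carboxyl group sits on a quaternary carbon flanked by another quaternary carbon, so an ester that must be attacked at the carbonyl carbon would resist cleavage. A silylethyl ester is cleaved at silicon, under conditions that leave the diene and the ring alkenes alone, and it masks the acid through the ruthenium and palladium steps.

**Diene 26 from vinyl compound 24 and bromide 25.** The C5–C6 bond is cut as a Heck coupling. C4–C5 stays a plain vinyl group until the end, so the conjugated diene never meets the metathesis catalyst, and the styryl half comes from commercial 25. Since C3 is quaternary, β-hydride elimination after insertion can only go toward C5, which makes the coupling regiochemically clean. The forward reaction has to insert a hindered vinyl group and give the (E,E) geometry.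

**Bicycle 24 from cyclobutene 23 (key disconnection).** Both ring alkenes are cut and C9 is rejoined to C12; C8 becomes the terminus of a vinyl group on C3 and C13 an isopropenyl group on C14. C3 then carries two identical vinyl groups and is not yet a stereocentre. The gain is that two rings, two trisubstituted alkenes and the C3 stereocentre arise in one strain-driven step from a compound whose four stereocentres (C10, C11, C14, C15) are already in place. The forward reaction must choose one of two diastereotopic vinyl groups and must open the cyclobutene before anything else closes.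

**Ester 23 from acid 22.** A protecting-group change only; it is placed after the Claisen step because that step delivers the free acid.

**Acid 22 from ester 19; 19 from alcohol 10 and acid 17.** The C14–C15 bond is cut as an Ireland–Claisen bond. Only this cut produces the isopropenyl group on C14 automatically, from the allylic transposition of a 2-methylallyl ester. It also joins the two halves of the molecule and sets C14 and C15 in a single cyclic transition state. The forward reaction needs a defined ketene acetal geometry and has to discriminate the faces of the C13=C14 alkene through the cyclobutene stereocentres.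

**Acid 17 from ester 16, dienol 13 and orthoester 14; 13 from iodide 12 and alkynol 11.** The C3–C15 bond is cut as a Johnson–Claisen bond. The quaternary carbon C3 with its two vinyl groups arises from a 3,3-disubstituted allylic alcohol with no stereochemical issue, because C3 is not stereogenic at this stage and C15 is later enolised.

**Alcohol 10 from enoate 9; 9 from ester 6 and phosphonate 7 through aldehyde 8.** The C13=C14 bond is cut as a Horner–Wadsworth–Emmons olefination. Aldehyde 8 is both epimerisable at C10 and prone to electrocyclic ring opening, so it is made and consumed in one pot.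

**Ester 6 from salt 4, racemic acid 3, lactone 2 and pyranone 1.** A thermal [2+2] of an alkyne with an (E)-enoate would place the C10 and C11 substituents trans and lead to the C11 epimer of the target, so the cis ring is made differently. In the cyclobutene, C9 and C11 both carry a methyl group and flank C12. The C11–H bond is therefore cut back to an allylic C–O bond of the bicyclic lactone 2, which is the photochemical valence isomer of commercial 1. Ionisation of that C–O bond gives a symmetric 1,3-dimethylcyclobutenyl system, so there is no regiochemical question, and hydride delivery anti to the carboxylate sets the cis relationship. The acid obtained is racemic and is resolved as the salt 4.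

## Alternatives that were turned down

**Alternative 1:** The five-membered ring is cut at C13–C14 and C10–C11 (phosphine-catalysed [3+2] annulation). A nucleophilic phosphine would add to a γ-methyl allenic ester, and the zwitterion would add across the C10=C14 bond of an open-chain (E)-enone that already holds C3 and C15. The product would be cyclopentene A1, with an ester on C13, the methyl on C11 and an acetyl group on C10.
- For it: the annulation is catalytic, needs no photochemistry and, with a chiral phosphine, no resolution. C3 is a fixed stereocentre before any ring is made, so the vinyl-group selection of the chosen key step does not arise. On these points it is stronger.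
- Against it: the vicinal quaternary carbons C3 and C15 must be set on an acyclic chain. The acceptor carbon C14 is bonded to quaternary C15, which slows the addition and leaves face selection to open-chain induction. Three stereocentres (C10, C11, C14) and the α/γ regiochemistry of the allenoate are decided at once.
- Distance from the target: in A1 the C13 ester must still be reduced to a methyl group, the six-membered ring must be closed between the acetyl group and the C3 vinyl group, and the silyloxymethyl group must be turned into the dienyl arm.
- In comparison, the chosen route makes both rings and both ring alkenes in one step with every carbon at its final oxidation level, and has C10, C11 and C14 fixed before that step.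

**Alternative 2:** The C15–methyl and C3–ethyl bonds are cut (conjugate methylation followed by enolate ethylation on a lactone template). A methylcuprate would add to C15 of a tricyclic butenolide whose C3=C15 bond is conjugated to the lactone carbonyl, and the enolate would be ethylated at C3. The product would be the cis-fused lactone A2 with both quaternary centres.
- For it: both quaternary stereocentres are set in one pot under ring control, and C3 no longer depends on a choice between two like groups. This is stronger than the chosen route on its weakest point.
- Against it: the whole trans-fused diene with C10, C11 and C14 must be built first, so the ring construction is moved elsewhere. The acceptor is β,β-disubstituted, and cuprate additions that create quaternary carbons are slow. The enolate is extended through C8=C9 and can be alkylated at C9.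
- Distance from the target: in A2 the lactone carbonyl has to become the first carbon of the dienyl arm and the CH2O carbon has to be oxidised to the acid, several redox steps on a hindered framework.
- In comparison, the chosen route offers the ring construction itself and ends two steps after the key step without redox corrections.

**Alternative 3:** The bonds C10–C14, C11–C12 and C12–C13 are cut (rhodium-catalysed carbonylative [2+2+1] cyclisation of a dienyne). The alkyne on C15 and the outer (E)-propenyl alkene of a diene attached to C3 would be joined with a one-carbon carbonyl unit. The product would be the bicyclic enone A3, with a ketone at C12 and the alkene at C13=C14.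
- For it: both rings and three C–C bonds form in one step from an open chain. It has as much ring-forming power as the chosen key step, and it makes the C10–C14 σ bond that the chosen route has to build by Claisen chemistry. On bond count it is stronger.
- Against it: the product has the wrong pattern. The C12 ketone must be removed and the alkene moved from C13=C14 to C12=C13 while H14 is installed trans to H10, a reductive transposition whose stereochemical outcome on a hydrindane is uncertain. The quaternary pair C3/C15 again has to be made on an open chain. The tether contains a (Z)-trisubstituted alkene, and six-membered ring formation in this cyclisation is slower than five-membered.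
- In comparison, the chosen route places both alkenes directly where the target has them, with the ring fusion already defined.

Key step: step 14

Remark on the chemistry: step 3 is written for the enantiomer of 1-phenylethylamine whose salt with the (1R,4R) acid is the less soluble diastereomer.

## Route

Step 1
Reactants: 1 4,6-dimethyl-2H-pyran-2-one
Product: 2 rac-1,5-dimethyl-2-oxabicyclo[2.2.0]hex-5-en-3-one (cis-fused; kept as a cold solution)
Conditions: hν (300 nm, Pyrex), Et2O, −20 °C
Reagents that add atoms: none
Why: Photochemical disrotatory 4π electrocyclisation of the pyranone diene to its bicyclic valence isomer, a known reaction of 2-pyranones; the cis ring fusion is enforced by geometry, and low temperature in an aprotic solvent preserves the labile tertiary allylic C–O bond.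

Step 2
Reactants: 2 rac-1,5-dimethyl-2-oxabicyclo[2.2.0]hex-5-en-3-one
Product: 3 rac-(1R,4R)-2,4-dimethylcyclobut-2-ene-1-carboxylic acid (cis)
Conditions: Pd(PPh3)4 (5 mol%), HCO2H, Et3N, THF, −20 → 0 °C
Reagents that add atoms: none
Why: Palladium-catalysed allylic hydrogenolysis with formate; zerovalent palladium ionises the allylic C–O bond with inversion to a cyclobutenyl allyl complex whose two termini are equivalent, and hydride passes from palladium to either terminus on the face opposite the carboxylate. The methyl group on the reduced carbon is thereby pushed cis to the carboxyl group, so the cis acid should form, as a racemate.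

Step 3
Reactants: 3 rac-(1R,4R)-2,4-dimethylcyclobut-2-ene-1-carboxylic acid
Product: 4 1-phenylethan-1-aminium (1R,4R)-2,4-dimethylcyclobut-2-ene-1-carboxylate
Conditions: the appropriate enantiomer of 1-phenylethylamine (0.55 equiv), EtOAc/hexane, two crystallisations
Reagents that add atoms: 1-phenylethylamine, CC(N)c1ccccc1
Why: Classical resolution through diastereomeric ammonium salts; only the absolute configuration is selected here, since the cis relationship was fixed in step 2.

Step 4
Reactants: 4 1-phenylethan-1-aminium (1R,4R)-2,4-dimethylcyclobut-2-ene-1-carboxylate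
Product: 6 methyl (1R,4R)-2,4-dimethylcyclobut-2-ene-1-carboxylate, via free acid 5 (not isolated)
Conditions: dilute aq. HCl, Et2O; then Me3SiCHN2, MeOH/Et2O, 0 °C
Reagents that add atoms: (trimethylsilyl)diazomethane, C[Si](C)(C)C=[N+]=[N-]
Why: Acidification frees the acid and diazoalkane methylation esterifies it without base, so the epimerisable, allylic C10 is never exposed to enolising conditions.

Step 5
Reactants: 6 methyl (1R,4R)-2,4-dimethylcyclobut-2-ene-1-carboxylate; 7 triethyl 2-phosphonopropionate
Product: 9 ethyl (2E)-3-[(1S,4R)-2,4-dimethylcyclobut-2-en-1-yl]-2-methylprop-2-enoate, via cyclobutenecarbaldehyde 8 (not isolated)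
Conditions: iBu2AlH (1.05 equiv), CH2Cl2, −78 °C; then 7/NaH in THF, −78 → 0 °C
Reagents that add atoms: none
Why: Half-reduction of the ester to the aluminium hemiacetal followed by Horner–Wadsworth–Emmons olefination in the same pot; aldehyde 8 is released only in the presence of the phosphonate anion, which limits C10 epimerisation and electrocyclic ring opening. The α-methyl phosphonate should give the (E)-trisubstituted enoate.

Step 6
Reactants: 9 ethyl (2E)-3-[(1S,4R)-2,4-dimethylcyclobut-2-en-1-yl]-2-methylprop-2-enoate
Product: 10 (2E)-3-[(1S,4R)-2,4-dimethylcyclobut-2-en-1-yl]-2-methylprop-2-en-1-ol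
Conditions: iBu2AlH (2.2 equiv), CH2Cl2, −78 °C
Reagents that add atoms: none
Why: 1,2-Reduction of an α,β-unsaturated ester to the allylic alcohol with an aluminium hydride; the alkene geometry and the ring stereocentres are not involved.

Step 7
Reactants: 11 pent-2-yn-1-ol
Product: 12 (2Z)-3-iodopent-2-en-1-ol
Conditions: NaAlH2(OCH2CH2OMe)2, THF, 0 °C → rt; then I2, −78 → 0 °C
Reagents that add atoms: iodine, II
Why: trans-Hydroalumination of a propargylic alcohol through its alkoxy-aluminate places aluminium on the carbon remote from oxygen, and iodinolysis with retention gives the (Z)-3-iodo allylic alcohol.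

Step 8
Reactants: 12 (2Z)-3-iodopent-2-en-1-ol
Product: 13 (2Z)-3-ethylpenta-2,4-dien-1-ol
Conditions: Bu3SnCH=CH2, Pd(PPh3)4 (5 mol%), DMF, 50 °C
Reagents that add atoms: tributyl(vinyl)stannane, C=C[Sn](CCCC)(CCCC)CCCC
Why: Stille coupling of an alkenyl iodide with retention of geometry; the free hydroxyl group is tolerated.

Step 9
Reactants: 13 (2Z)-3-ethylpenta-2,4-dien-1-ol; 14 triethyl orthopropionate
Product: 16 ethyl 3-ethenyl-3-ethyl-2-methylpent-4-enoate (racemic), via mixed ketene acetal 15 (not isolated)
Conditions: 14 (5 equiv), EtCO2H (cat.), 135 °C, EtOH distilled off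
Reagents that add atoms: none
Why: Johnson–Claisen rearrangement; the [3,3] shift of ketene acetal 15 forms the C3–C15 bond at the disubstituted allyl terminus and creates the quaternary carbon bearing ethyl and two vinyl groups. The dienol geometry is irrelevant because C3 is not stereogenic.

Step 10
Reactants: 16 ethyl 3-ethenyl-3-ethyl-2-methylpent-4-enoate
Product: 17 3-ethenyl-3-ethyl-2-methylpent-4-enoic acid (racemic)
Conditions: KOH, EtOH/H2O, 80 °C; then dilute aq. HCl
Reagents that add atoms: potassium hydroxide, [K+].[OH-]
Why: Saponification of a hindered but still enolisable ethyl ester under forcing conditions; the 1,4-diene has no acidic or conjugating position that would be affected.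

Step 11
Reactants: 17 3-ethenyl-3-ethyl-2-methylpent-4-enoic acid; 10 (2E)-3-[(1S,4R)-2,4-dimethylcyclobut-2-en-1-yl]-2-methylprop-2-en-1-ol
Product: 19 (2E)-3-[(1S,4R)-2,4-dimethylcyclobut-2-en-1-yl]-2-methylprop-2-en-1-yl 3-ethenyl-3-ethyl-2-methylpent-4-enoate (both epimers at the acyl α-carbon), via acid chloride 18 (not isolated)
Conditions: (COCl)2, DMF (cat.), CH2Cl2, 0 °C → rt; then 10, pyridine, DMAP (cat.), CH2Cl2, 0 °C → rt
Reagents that add atoms: none
Why: Acylation of a primary allylic alcohol by an acid chloride, the most dependable esterification for an acid with a quaternary β-carbon; the α-centre of the acid is a mixture and is erased in the next step.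

Step 12
Reactants: 19 (2E)-3-[(1S,4R)-2,4-dimethylcyclobut-2-en-1-yl]-2-methylprop-2-en-1-yl 3-ethenyl-3-ethyl-2-methylpent-4-enoate
Product: 22 (2R,3R)-3-[(1S,4R)-2,4-dimethylcyclobut-2-en-1-yl]-2-(3-ethylpenta-1,4-dien-3-yl)-2,4-dimethylpent-4-enoic acid, via silyl ketene acetal 20 (not isolated), via trimethylsilyl ester 21 (not isolated)
Conditions: LiN(iPr)2, THF/HMPA (4:1), −78 °C; Me3SiCl; −78 → 60 °C; then dilute aq. HCl to pH 4, 0 °C
Reagents that add atoms: none
Why: Ireland–Claisen rearrangement, forming C14–C15 and the isopropenyl group. Enolisation in the dissociating medium is expected to place the bulky tertiary-alkyl group syn to the silylated oxygen (Z ketene acetal 20), and a chair transition state with the (E)-allyl unit then gives the 14R,15R relationship. With H10 eclipsing the alkene (allylic 1,3-strain against the C13 methyl), the cis C11 methyl blocks one face of C14, so C15 should add anti to it.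

Step 13
Reactants: 22 (2R,3R)-3-[(1S,4R)-2,4-dimethylcyclobut-2-en-1-yl]-2-(3-ethylpenta-1,4-dien-3-yl)-2,4-dimethylpent-4-enoic acid
Product: 23 2-(trimethylsilyl)ethyl (2R,3R)-3-[(1S,4R)-2,4-dimethylcyclobut-2-en-1-yl]-2-(3-ethylpenta-1,4-dien-3-yl)-2,4-dimethylpent-4-enoate
Conditions: Me3SiCH2CH2OH, PPh3, DIAD, THF, 0 °C → rt
Reagents that add atoms: 2-(trimethylsilyl)ethanol, C[Si](C)(C)CCO
Why: Mitsunobu esterification; the carboxylate attacks the activated primary alcohol, so the hindrance at the acyl carbon does not matter and no stereocentre is touched.

Step 14
Reactants: 23 2-(trimethylsilyl)ethyl (2R,3R)-3-[(1S,4R)-2,4-dimethylcyclobut-2-en-1-yl]-2-(3-ethylpenta-1,4-dien-3-yl)-2,4-dimethylpent-4-enoate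
Product: 24 2-(trimethylsilyl)ethyl (1R,3aR,4R,5S,7aS)-5-ethenyl-5-ethyl-1,3,4,7-tetramethyl-3a,4,5,7a-tetrahydro-1H-indene-4-carboxylate
Conditions: second-generation Hoveyda–Grubbs catalyst RuCl2(H2IMes)(=CH-C6H4-2-OiPr) (10 mol%), toluene (0.002 M), 80 °C
Reagents that add atoms: none
Why: Ring-rearrangement metathesis (ring opening and double ring closure) of a strained cyclobutene with tethered alkenes, a known reaction class; only the choice between two diastereotopic vinyl groups is without close model. The ruthenium benzylidene exchanges reversibly onto either C3 vinyl group; the C8 alkylidene adds across the strained C9=C12 bond, and cycloreversion of the metallacyclobutane forms C8=C9, closes the six-membered ring (C3, C8, C9, C10, C14, C15) and moves ruthenium to C12. The C12 alkylidene then undergoes ring-closing metathesis with the 1,1-disubstituted alkene on C14, which forms C12=C13, closes the five-membered ring (C10 to C14) and releases the catalyst as a methylidene; the two lost methylene carbons leave as ethene. Relief of cyclobutene strain makes the opening irreversible and pays for two trisubstituted alkenes. C10, C11, C14 and C15 are not touched, so the trans ring fusion and the C11 configuration come directly from 23. The one new stereocentre, C3, is set by which vinyl group closes: in the half-chair of the forming cyclohexene the ring bonds at C10 and C14 are equatorial and the C15 methyl is axial, and the target needs the spectator vinyl group axial (anti to that methyl) and the ethyl group equatorial, which puts the slimmer sp2 group in the axial site. This preference is expected to be modest and must be established by experiment. High dilution suppresses intermolecular ring-opening oligomerisation, and the strain-driven opening is expected to outrun five-ring closure of the C8 alkylidene onto the isopropenyl group.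

Step 15
Reactants: 24 2-(trimethylsilyl)ethyl (1R,3aR,4R,5S,7aS)-5-ethenyl-5-ethyl-1,3,4,7-tetramethyl-3a,4,5,7a-tetrahydro-1H-indene-4-carboxylate; 25 (E)-β-bromostyrene
Product: 26 2-(trimethylsilyl)ethyl (1R,3aR,4R,5S,7aS)-5-ethyl-1,3,4,7-tetramethyl-5-[(1E,3E)-4-phenylbuta-1,3-dien-1-yl]-3a,4,5,7a-tetrahydro-1H-indene-4-carboxylate
Conditions: Pd(OAc)2 (10 mol%), P(o-tol)3, Et3N, DMF, 90 °C
Reagents that add atoms: none
Why: Heck coupling of an alkenyl bromide with a terminal alkene; after oxidative addition to zerovalent palladium the styryl group adds to the terminal carbon of the C3 vinyl group, and syn β-hydride elimination can only occur away from quaternary C3, giving the (E,E)-diene. The trisubstituted ring alkenes are too hindered to insert.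

Step 16
Reactants: 26 2-(trimethylsilyl)ethyl (1R,3aR,4R,5S,7aS)-5-ethyl-1,3,4,7-tetramethyl-5-[(1E,3E)-4-phenylbuta-1,3-dien-1-yl]-3a,4,5,7a-tetrahydro-1H-indene-4-carboxylate
Product: 27 (1R,3aR,4R,5S,7aS)-5-ethyl-1,3,4,7-tetramethyl-5-[(1E,3E)-4-phenylbuta-1,3-dien-1-yl]-3a,4,5,7a-tetrahydro-1H-indene-4-carboxylic acid (CNP0200738.1)
Conditions: Bu4NF, THF, rt; then dilute aq. HCl to pH 4, 0 °C
Reagents that add atoms: none
Why: Fluoride attacks silicon and the 2-silylethyl ester fragments to carboxylate, ethene and fluorosilane; no nucleophile has to reach the hindered carbonyl carbon, and the diene and ring alkenes are inert to fluoride.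

## Compound list

1 | 4,6-dimethyl-2H-pyran-2-one | CC1=CC(=O)OC(C)=C1 | starting material
2 | rac-1,5-dimethyl-2-oxabicyclo[2.2.0]hex-5-en-3-one (cis-fused; racemate, one enantiomer drawn) | O=C1O[C@]2(C)C=C(C)[C@H]12 | intermediate
3 | rac-(1R,4R)-2,4-dimethylcyclobut-2-ene-1-carboxylic acid (cis; racemate, one enantiomer drawn) | OC(=O)[C@H]1C(C)=C[C@H]1C | intermediate
4 | 1-phenylethan-1-aminium (1R,4R)-2,4-dimethylcyclobut-2-ene-1-carboxylate (one diastereomer; the structures do not show the hand of the amine) | CC([NH3+])c1ccccc1.[O-]C(=O)[C@H]1C(C)=C[C@H]1C | intermediate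
5 | (1R,4R)-2,4-dimethylcyclobut-2-ene-1-carboxylic acid | OC(=O)[C@H]1C(C)=C[C@H]1C | intermediate (not isolated)
6 | methyl (1R,4R)-2,4-dimethylcyclobut-2-ene-1-carboxylate | COC(=O)[C@H]1C(C)=C[C@H]1C | intermediate
7 | triethyl 2-phosphonopropionate (ethyl 2-(diethoxyphosphoryl)propanoate) | CCOC(=O)C(C)P(=O)(OCC)OCC | starting material
8 | (1R,4R)-2,4-dimethylcyclobut-2-ene-1-carbaldehyde | O=C[C@H]1C(C)=C[C@H]1C | intermediate (not isolated)
9 | ethyl (2E)-3-[(1S,4R)-2,4-dimethylcyclobut-2-en-1-yl]-2-methylprop-2-enoate | CCOC(=O)/C(C)=C/[C@H]1C(C)=C[C@H]1C | intermediate
10 | (2E)-3-[(1S,4R)-2,4-dimethylcyclobut-2-en-1-yl]-2-methylprop-2-en-1-ol | OC/C(C)=C/[C@H]1C(C)=C[C@H]1C | intermediate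
11 | pent-2-yn-1-ol | CCC#CCO | starting material
12 | (2Z)-3-iodopent-2-en-1-ol | OC/C=C(\I)CC | intermediate
13 | (2Z)-3-ethylpenta-2,4-dien-1-ol | OC/C=C(\C=C)CC | intermediate
14 | triethyl orthopropionate (1,1,1-triethoxypropane) | CCC(OCC)(OCC)OCC | starting material
15 | 1-ethoxy-1-{[(2Z)-3-ethylpenta-2,4-dien-1-yl]oxy}prop-1-ene (ketene acetal, enol ether geometry not fixed) | CC=C(OCC)OC/C=C(\C=C)CC | intermediate (not isolated)
16 | ethyl 3-ethenyl-3-ethyl-2-methylpent-4-enoate (racemic) | CCOC(=O)C(C)C(CC)(C=C)C=C | intermediate
17 | 3-ethenyl-3-ethyl-2-methylpent-4-enoic acid (racemic) | OC(=O)C(C)C(CC)(C=C)C=C | intermediate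
18 | 3-ethenyl-3-ethyl-2-methylpent-4-enoyl chloride (racemic) | ClC(=O)C(C)C(CC)(C=C)C=C | intermediate (not isolated)
19 | (2E)-3-[(1S,4R)-2,4-dimethylcyclobut-2-en-1-yl]-2-methylprop-2-en-1-yl 3-ethenyl-3-ethyl-2-methylpent-4-enoate (both epimers at the acyl α-carbon) | CCC(C=C)(C=C)C(C)C(=O)OC/C(C)=C/[C@H]1C(C)=C[C@H]1C | intermediate
20 | {[(1Z)-1-({(2E)-3-[(1S,4R)-2,4-dimethylcyclobut-2-en-1-yl]-2-methylprop-2-en-1-yl}oxy)-3-ethenyl-3-ethyl-2-methylpenta-1,4-dien-1-yl]oxy}trimethylsilane | CCC(C=C)(C=C)/C(C)=C(\O[Si](C)(C)C)OC/C(C)=C/[C@H]1C(C)=C[C@H]1C | intermediate (not isolated)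
21 | trimethylsilyl (2R,3R)-3-[(1S,4R)-2,4-dimethylcyclobut-2-en-1-yl]-2-(3-ethylpenta-1,4-dien-3-yl)-2,4-dimethylpent-4-enoate | CCC(C=C)(C=C)[C@](C)(C(=O)O[Si](C)(C)C)[C@@H](C(C)=C)[C@H]1C(C)=C[C@H]1C | intermediate (not isolated)
22 | (2R,3R)-3-[(1S,4R)-2,4-dimethylcyclobut-2-en-1-yl]-2-(3-ethylpenta-1,4-dien-3-yl)-2,4-dimethylpent-4-enoic acid | CCC(C=C)(C=C)[C@](C)(C(=O)O)[C@@H](C(C)=C)[C@H]1C(C)=C[C@H]1C | intermediate
23 | 2-(trimethylsilyl)ethyl (2R,3R)-3-[(1S,4R)-2,4-dimethylcyclobut-2-en-1-yl]-2-(3-ethylpenta-1,4-dien-3-yl)-2,4-dimethylpent-4-enoate | CCC(C=C)(C=C)[C@](C)(C(=O)OCC[Si](C)(C)C)[C@@H](C(C)=C)[C@H]1C(C)=C[C@H]1C | intermediate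
24 | 2-(trimethylsilyl)ethyl (1R,3aR,4R,5S,7aS)-5-ethenyl-5-ethyl-1,3,4,7-tetramethyl-3a,4,5,7a-tetrahydro-1H-indene-4-carboxylate | CC[C@]1(C=C)C=C(C)[C@H]2[C@H](C)C=C(C)[C@@H]2[C@@]1(C)C(=O)OCC[Si](C)(C)C | intermediate
25 | (E)-β-bromostyrene, [(E)-2-bromoethenyl]benzene | Br/C=C/c1ccccc1 | starting material
26 | 2-(trimethylsilyl)ethyl (1R,3aR,4R,5S,7aS)-5-ethyl-1,3,4,7-tetramethyl-5-[(1E,3E)-4-phenylbuta-1,3-dien-1-yl]-3a,4,5,7a-tetrahydro-1H-indene-4-carboxylate | CC[C@]1(/C=C/C=C/c2ccccc2)C=C(C)[C@H]2[C@H](C)C=C(C)[C@@H]2[C@@]1(C)C(=O)OCC[Si](C)(C)C | intermediate
27 | (1R,3aR,4R,5S,7aS)-5-ethyl-1,3,4,7-tetramethyl-5-[(1E,3E)-4-phenylbuta-1,3-dien-1-yl]-3a,4,5,7a-tetrahydro-1H-indene-4-carboxylic acid | CC[C@]1(/C=C/C=C/c2ccccc2)C=C(C)[C@H]2[C@H](C)C=C(C)[C@@H]2[C@@]1(C)C(=O)O | target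

## Step count and least certain steps

Total: 16 steps. Longest linear sequence: 12 steps (1 to 27 through steps 1–6 and 11–16); the second branch (11 to 17) has 4 steps.

**Step 14 (key step).** Three things may go wrong.
- Discrimination between the two diastereotopic vinyl groups may be weak, giving both C3 epimers. They are diastereomers and separable at 24, but a reversed preference cannot be corrected without changing the C3 substituents.
- The cyclobutene may be opened intermolecularly, leading to oligomers.
- The C8 alkylidene may close onto the isopropenyl group before the cyclobutene opens.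

Fallback, from 23 back to 24: the cascade is split into two operations. Ring-opening cross-metathesis of 23 with ethene (second-generation Grubbs catalyst, ethene atmosphere, dilute CH2Cl2) should give the acyclic pentaene 2-(trimethylsilyl)ethyl ester with a C9 isopropenyl and a C12 vinyl group F1. A separate ring-closing metathesis of F1 is then started at the least hindered alkene, the new C12 vinyl group, so the five-membered ring closes first and the six-membered ring second, giving 24. Any disubstituted seven-membered ring formed between the C12 and C3 vinyl groups can reopen under ethene, whereas the trisubstituted ring alkenes of 24 cannot.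

**Step 12.** Enolisation at the α-carbon next to quaternary C3 may be slow or may give the other ketene acetal geometry (the C15 epimer), and face selection at C14 rests on one methyl group (the C14/C15 diastereomer pair). The congested rearrangement may also need temperatures at which the alkenyl-substituted cyclobutene begins to ring-open.

Fallback, from 10 back to 22: the two bonds to C15 are made in two separate Claisen steps.
- Alcohol 10 is acylated with propionyl chloride and pyridine to (2E)-3-[(1S,4R)-2,4-dimethylcyclobut-2-en-1-yl]-2-methylprop-2-en-1-yl propanoate F2.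
- Ireland–Claisen rearrangement of this simple propionate (LiN(iPr)2, THF, Me3SiCl), whose enolate geometry is well controlled, gives (2R,3S)-3-[(1S,4R)-2,4-dimethylcyclobut-2-en-1-yl]-2,4-dimethylpent-4-enoic acid F3.
- Esterification with dienol 13 (DCC, DMAP) gives the (2Z)-3-ethylpenta-2,4-dien-1-yl ester of that acid F4.
- A second Ireland–Claisen rearrangement forms C3–C15 and returns acid 22.

The face-selection question at C14 remains, but each enolisation and each bond formation is less congested.

**Step 2 (with the lability of 2 from step 1).** The tertiary allylic lactone may be lost by solvolysis or thermal reversion before reduction. The allyl complex may also exchange faces, so that hydride arrives on the carboxylate side and gives the trans acid.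

Fallback, from 2 back to 3: a metal-free ionic reduction, in which Et3SiH with BF3·OEt2 in CH2Cl2 at −78 °C delivers hydride from outside to the cyclobutenyl cation on the face away from the carboxylate; no new compound is involved (F0).

**Step 3.** The two diastereomeric salts may not differ enough in solubility, so crystallisation brings no enrichment.

Fallback, from 3 back to 9: a covalent separation.
- Acid 3 is activated with pivaloyl chloride and Et3N and coupled with the lithium salt of (S)-4-benzyl-1,3-oxazolidin-2-one.
- The two imides are separated on silica, giving (4S)-4-benzyl-3-{[(1R,4R)-2,4-dimethylcyclobut-2-en-1-yl]carbonyl}-1,3-oxazolidin-2-one F5.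
- LiBH4 in wet THF releases the auxiliary and gives [(1R,4R)-2,4-dimethylcyclobut-2-en-1-yl]methanol F6.
- Dess–Martin oxidation in the presence of ethyl 2-(triphenylphosphoranylidene)propanoate generates aldehyde 8 and converts it at once into enoate 9.

**Step 15.** Insertion into the vinyl group on quaternary C3 may be slow, so that homocoupling and oligomerisation of bromide 25 take over, and palladium hydride may shift the new diene.

Fallback, from 24 back to 26: cross-metathesis of 24 with pinacol vinylboronate (second-generation Hoveyda–Grubbs catalyst) gives the (E)-alkenyl pinacol boronate of 24 F7. Suzuki coupling of F7 with 25 (Pd(PPh3)4, aq. K3PO4, THF) then gives 26.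

## Further compounds

F1 | step 14 | 2-(trimethylsilyl)ethyl ester, ring-opened pentaene from ethenolysis of 23 (C9 as isopropenyl, C12 as vinyl; C10, C11, C14, C15 unchanged) | CCC(C=C)(C=C)[C@](C)(C(=O)OCC[Si](C)(C)C)[C@@H](C(C)=C)[C@@H](C(C)=C)[C@H](C)C=C
F2 | step 12 | (2E)-3-[(1S,4R)-2,4-dimethylcyclobut-2-en-1-yl]-2-methylprop-2-en-1-yl propanoate | CCC(=O)OC/C(C)=C/[C@H]1C(C)=C[C@H]1C
F3 | step 12 | (2R,3S)-3-[(1S,4R)-2,4-dimethylcyclobut-2-en-1-yl]-2,4-dimethylpent-4-enoic acid | C[C@@H](C(=O)O)[C@@H](C(C)=C)[C@H]1C(C)=C[C@H]1C
F4 | step 12 | (2Z)-3-ethylpenta-2,4-dien-1-yl (2R,3S)-3-[(1S,4R)-2,4-dimethylcyclobut-2-en-1-yl]-2,4-dimethylpent-4-enoate | C[C@@H](C(=O)OC/C=C(\C=C)CC)[C@@H](C(C)=C)[C@H]1C(C)=C[C@H]1C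
F0 | step 2 | none | none
F5 | step 3 | (4S)-4-benzyl-3-{[(1R,4R)-2,4-dimethylcyclobut-2-en-1-yl]carbonyl}-1,3-oxazolidin-2-one | O=C([C@H]1C(C)=C[C@H]1C)N1[C@@H](Cc2ccccc2)COC1=O
F6 | step 3 | [(1R,4R)-2,4-dimethylcyclobut-2-en-1-yl]methanol | OC[C@H]1C(C)=C[C@H]1C
F7 | step 15 | 2-(trimethylsilyl)ethyl (1R,3aR,4R,5S,7aS)-5-ethyl-1,3,4,7-tetramethyl-5-[(E)-2-(4,4,5,5-tetramethyl-1,3,2-dioxaborolan-2-yl)ethenyl]-3a,4,5,7a-tetrahydro-1H-indene-4-carboxylate | CC[C@]1(/C=C/B2OC(C)(C)C(C)(C)O2)C=C(C)[C@H]2[C@H](C)C=C(C)[C@@H]2[C@@]1(C)C(=O)OCC[Si](C)(C)C
A1 | alternative 1 | cyclopentene from the phosphine-catalysed annulation (ester on C13, methyl on C11, acetyl on C10) | CC[C@](CO[Si](C)(C)C(C)(C)C)(C=C)[C@](C)(C(=O)OC)[C@H]1C(C(=O)OCC)=C[C@@H](C)[C@@H]1C(C)=O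
A2 | alternative 2 | cis-fused tricyclic lactone with both quaternary centres | CC[C@]12C=C(C)[C@H]3[C@H](C)C=C(C)[C@@H]3[C@@]1(C)COC2=O
A3 | alternative 3 | bicyclic enone with the ketone at C12 and the alkene at C13=C14 | CC[C@]1(CO[Si](C)(C)C(C)(C)C)C=C(C)[C@H]2[C@H](C)C(=O)C(C)=C2[C@@]1(C)C(=O)OC
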